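(All runs were generated by integration with made-up constants, noise included.)

Slowness is oak's way: it runs on 40 mM of free catalyst for 1.5 h, against 150 mM for 0.40 h in elm.

| flask | left-handed substrate | right-handed substrate | reagent | free catalyst | racemization catalyst | impurity | remark | time |
|---|---|---|---|---|---|---|---|---|
| zeta | 0.80 M | 0.80 M | 2.4 M | 48 mM | 1.6 mM | 0.97 mM | run made earlier |  |
| eta | 0.80 M | 0.80 M | 2.4 M | 230 mM | 1.6 mM | 0.97 mM | run made earlier |  |
| delta | 0.80 M | 0.80 M | 2.4 M | 40 mM | 1.6 mM | 1.6 mM | run made earlier |  |
| elm | 0.80 M | 0.80 M | 2.40 M | 150 mM | 1.6 mM | 1.5 mM |  | 0.40 h |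
| oak | 0.80 M | 0.80 M | 2.40 M | 40 mM | 1.6 mM | 0.97 mM |  | 1.5 h |

| run | time / min | left-handed product / % | left-handed substrate / % |
|---|---|---|---|
| zeta | 8.00 | 5.7 | 45.2 |
| zeta | 20.0 | 12.3 | 38.0 |
| zeta | 40.0 | 20.8 | 29.2 |
| zeta | 60.0 | 29.3 | 22.1 |
| eta | 5.00 | 16.3 | 35.8 |
| eta | 12.0 | 26.2 | 22.1 |
| eta | 25.0 | 39.4 | 11.5 |
| eta | 60.0 | 49.7 | 2.6 |
| delta | 5.00 | 3.7 | 47.3 |
| delta | 12.0 | 6.6 | 43.4 |
| delta | 25.0 | 12.4 | 37.0 |
| delta | 60.0 | 25.2 | 25.4 |

(readings scatter by 0.5 percentage points)

- free catalyst is single-handed; left-handed substrate and right-handed substrate are mirror images of each other, charged as a racemate, each of them at the stated concentration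
- what was read earlier has a scatter of 0.5 percentage points, one standard deviation

* which of the two ends with the higher amount of left-handed product, in percent of the left-handed substrate and right-handed substrate together charged ("neither" if they lie within 2 percentage points) (elm / oak / neither)
* left-handed product at the end, in percent of the left-handed substrate and right-handed substrate together charged, elm
* left-handed product at the end, in percent of the left-handed substrate and right-handed substrate together charged, oak

Oak gets 60.0 mM·h of catalyst dose, the free catalyst charge multiplied by the time, and elm gets 60.0 mM·h. Turned round, the question is what would let one flask lead by 2 percentage points. Two ways are reckoned here.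

The first way is unequal doses. Zeta read 29.3% left-handed product at a dose of 48.0 mM·h, and eta read 39.4% at 95.8 mM·h. A straight line joining these two readings puts 31.8% at the dose of elm and oak. On that line, a lead of 2 points needs doses 9.47 mM·h apart, but these two stand 0 mM·h apart.

The second way is racemization, the dynamic part of a dynamic kinetic resolution, feeding one flask. Left-handed substrate plus left-handed product read 1.4 points above half of the charge at the last reading of zeta, which has oak's impurity, and 0.6 points above it in delta, which has more impurity and less free catalyst. Each reading carries a scatter of 0.5 points. Scaled at zeta's pace to oak's time, this reading gives an estimate of 2.1 points of fed substrate. Taken at the share of the left-handed charge that the line implies, 63.6%, this estimate gives oak a gain of 1.3 points, less than the margin. This reckoning therefore commits to a tie near 31.8%, with oak the likelier to edge ahead.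

The forecast says neither, with 31.3% for elm and 32% for oak, giving each flask its own figure where the line above gives one. Its ground: “Elm and oak have the same catalyst × time”.

The flasks give neither: elm 31.6%, oak 32.1%, a gap of 0.50 points, smaller than the margin.

    reagent + free catalyst + left-handed substrate → free catalyst + left-handed product (k = 0.00220 M⁻² s⁻¹)
    reagent + free catalyst + right-handed substrate → free catalyst + right-handed product (k = 2.30 × 10⁻⁵ M⁻² s⁻¹)
    left-handed substrate + racemization catalyst ⇌ right-handed substrate + racemization catalyst, rate k3*[racemization catalyst]*[left-handed substrate] forward; the back reaction follows from the equilibrium constant (k = 0.0560 M⁻¹ s⁻¹)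
    2 racemization catalyst → spent catalyst A (k = 0.0880 M⁻¹ s⁻¹)
    racemization catalyst + impurity → spent catalyst B (k = 12.0 M⁻¹ s⁻¹)
    racemization catalyst → spent catalyst C (k = 7.50 × 10⁻⁵ s⁻¹)

Oak read at 2.5 h has a dose of 100 mM·h, a little above eta's 95.8 mM·h, and the same line, run on to that dose, puts 40.3% there. That later oak flask holds 41.0% left-handed product.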